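The constants used here come from no measurement.

Follow one molecule of starting material.

starting material 35 mM; first nucleophile 45.5 mM; gas 5.1 mM (held); time 3.0 d

    starting material ⇌ intermediate (K1 = 0.254, k1 = 0.0299 min⁻¹)
    first nucleophile + intermediate ⇌ target (K2 = 49.2 L mol⁻¹, k2 = 6.91 L mol⁻¹ min⁻¹)
    second nucleophile + intermediate → other capture product (k3 = 23.5 L mol⁻¹ min⁻¹)
    target ⇌ isomer of the product (K4 = 2.61, k4 = 0.0859 min⁻¹)
    gas ⇌ second nucleophile, rate k5*(csat - [second nucleophile]) (k5 = 0.0726 min⁻¹, csat = 5.1 mM)

1. at 3.0 d, what has stopped the reaction, if anything has (the first nucleophile has run out first / forward and back rates have come level / it is still moving / all of the starting material has reacted)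
2. conversion of starting material at 3.0 d
3. amount of other capture product at 3.0 d, in percent of the starting material charged
4. amount of target if the flask were left three thousand times as long, in percent of the starting material charged

- at the start none of second nucleophile is dissolved
- the reaction counts as stopped when no species that holds the starting material changes by six tenths of a point or more over the second half of the time
- run time (flask): 3.0 d

- Call the first nucleophile N, the second nucleophile W and the other capture product Q.
- Starting material, intermediate, target and isomer form one pool, and Q is its exit.
- At balance, with N at its full charge, each intermediate stands with 3.94 of starting material and 8.08 of target and isomer together. The pool therefore holds 13.0 per intermediate.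
- With W at saturation, capture is pseudo-first-order in intermediate, with constant 0.120 min⁻¹.
- Add the first wait of 33.4 min for leaving starting material, and you have the mean capture time, 142 min, the average time from starting material to Q.
- Now the bound from above. Q cannot pass the charge of starting material, and the gas delivers at most 0.370 mM min⁻¹ of W. Full capture thus takes at least 94.5 min, far shorter than the run, so this bound stays at the full charge.
- Now the bound from below. Take a pessimistic case: the whole charge is shared between starting material and intermediate, which gives 7.09 mM of intermediate. Once W has risen from zero, supply against capture then puts W at 1.55 mM.
- That slow case gives a capture time of 391 min, which leaves you about 0.00161% of the pool at the asked time.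
- Tighten it: take W back at saturation late on. The run is 30.4 mean capture times long. You commit to complete capture, and no target in the long run.
- The forecast lies inside this bracket: all of the starting material has reacted, conversion 100%, Q 100%, target 0%, from “an irreversible, effectively unlimited drain”.
- The flask gives this: all of the starting material has reacted, conversion 100%, Q 100%, target in the long run 0%. After 0.600 d, Q in this flask already stands at 99.6%. Decay with the mean capture time as lifetime gives an estimated remainder of 0.228% there, and the flask shows 0.400%. The reckoning of the mean capture time holds no charge of starting material, so it stays 142 min in the neighbour flask with 21 mM of starting material. That neighbour flask gives 100% of Q at the asked time.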